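**Retrosynthetic overview**
1. Target ⇐ methanolysis of a C2 4-nitrobenzoate; ring A C–Br ⇐ Appel inversion of an (R)-carbinol made by CBS reduction; C2–OH configuration ⇐ Mitsunobu inversion.
2. Ring A (formed last) ⇐ Dieckmann cyclisation and decarboxylation of an (E)-alkylidene diester; the (E)-trisubstituted alkene ⇐ Ireland–Claisen rearrangement of an allylic isobutyrate made by Nozaki–Hiyama–Kishi coupling.
3. Hydrindane aldehyde ⇐ alkene cleavage after vinyl cuprate 1,4-addition and MeLi 1,2-addition to a 7-bromo-hydrindenone (enone from allylic oxidation).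
4. Five-membered ring (formed second) ⇐ aldol condensation of a 1,4-diketone from alkyne hydration; C7–Br ⇐ Appel inversion of an enzymatically set carbinol.
5. The six-membered ring is bought as 2-methylcyclohexane-1,3-dione; propargylation and ketoreductase desymmetrisation set the first stereocentres.

Assumption: a ketoreductase with anti-Prelog (R) preference for the prochiral propargyl dione is available from a commercial screening panel; hydrindane atoms are numbered C1–C7a as in indene and β is the face of the 7a-methyl group.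

**Step 1**
Reactants: 1 2-methylcyclohexane-1,3-dione; 2 3-bromoprop-1-yne
Product: 3 2-methyl-2-(prop-2-yn-1-yl)cyclohexane-1,3-dione
Conditions: NaOH (1 M aq), 60 °C
Reagents that add atoms: none
Why: Base-mediated C-alkylation (SN2) of the cyclic 1,3-dione enolate with the reactive propargylic bromide gives the prochiral quaternary dione.

**Step 2**
Reactants: 3 2-methyl-2-(prop-2-yn-1-yl)cyclohexane-1,3-dione
Product: 4 (2R,3R)-3-hydroxy-2-methyl-2-(prop-2-yn-1-yl)cyclohexan-1-one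
Conditions: ketoreductase ((R)-selective), NADP+ (cat.), i-PrOH (10 vol%), potassium phosphate buffer pH 7.0, 30 °C
Reagents that add atoms: none
Why: Ketoreductase-catalysed desymmetrising carbonyl reduction: the enzyme reduces one enantiotopic C=O from one face, fixing the quaternary C2 (R) and the carbinol C3 (R, OH cis to the propargyl arm) together as the first stereocentres of the route.

**Step 3**
Reactants: 4 (2R,3R)-3-hydroxy-2-methyl-2-(prop-2-yn-1-yl)cyclohexan-1-one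
Product: 5 (2R,3R)-3-[(tert-butyldimethylsilyl)oxy]-2-methyl-2-(prop-2-yn-1-yl)cyclohexan-1-one
Conditions: TBSCl, imidazole, DMF, 40 °C
Reagents that add atoms: tert-butyldimethylsilyl chloride, CC(C)(C)[Si](C)(C)Cl
Why: Imidazole-promoted silylation masks the β-hydroxy ketone so that the basic aldol step cannot trigger retro-aldol cleavage.

**Step 4**
Reactants: 5 (2R,3R)-3-[(tert-butyldimethylsilyl)oxy]-2-methyl-2-(prop-2-yn-1-yl)cyclohexan-1-one
Product: 6 (2R,3R)-3-[(tert-butyldimethylsilyl)oxy]-2-methyl-2-(2-oxopropyl)cyclohexan-1-one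
Conditions: Ph3PAuNTf2 (2 mol%), H2O (3 equiv), 1,4-dioxane, 60 °C
Reagents that add atoms: water, O
Why: Gold-catalysed Markovnikov hydration of the terminal alkyne, assisted by the neighbouring ketone oxygen, gives the methyl ketone under neutral conditions that leave the silyl ether intact.

**Step 5**
Reactants: 6 (2R,3R)-3-[(tert-butyldimethylsilyl)oxy]-2-methyl-2-(2-oxopropyl)cyclohexan-1-one
Product: 7 (7R,7aS)-7-[(tert-butyldimethylsilyl)oxy]-7a-methyl-1,4,5,6,7,7a-hexahydro-2H-inden-2-one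
Conditions: KOH, MeOH, 65 °C
Reagents that add atoms: none
Why: Intramolecular aldol condensation: the methyl ketone enolate closes the five-membered ring on the ring carbonyl and irreversible dehydration gives the cyclopentenone, with no stereocentre involved.

**Step 6**
Reactants: 7 (7R,7aS)-7-[(tert-butyldimethylsilyl)oxy]-7a-methyl-1,4,5,6,7,7a-hexahydro-2H-inden-2-one
Product: 8 (7R,7aS)-7-hydroxy-7a-methyl-1,4,5,6,7,7a-hexahydro-2H-inden-2-one
Conditions: HF (48% aq), MeCN, rt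
Reagents that add atoms: none
Why: Acidic fluoride desilylation frees the C7 carbinol, which sits axial and anti to the angular methyl in the hydrindenone chair.

**Step 7**
Reactants: 8 (7R,7aS)-7-hydroxy-7a-methyl-1,4,5,6,7,7a-hexahydro-2H-inden-2-one
Product: 9 (7S,7aS)-7-bromo-7a-methyl-1,4,5,6,7,7a-hexahydro-2H-inden-2-one
Conditions: PPh3, CBr4, toluene, 0 → 60 °C
Reagents that add atoms: tetrabromomethane, BrC(Br)(Br)Br
Why: Appel reaction: bromide displaces the axial alkoxyphosphonium group by SN2 with inversion, so the 7α-OH becomes the equatorial 7β-Br of the target.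

**Step 8**
Reactants: 9 (7S,7aS)-7-bromo-7a-methyl-1,4,5,6,7,7a-hexahydro-2H-inden-2-one
Product: 10 (2S,7S,7aS)-7-bromo-7a-methyl-2,4,5,6,7,7a-hexahydro-1H-inden-2-ol (2β-OH)
Conditions: NaBH4, CeCl3·7H2O, MeOH, −78 °C
Reagents that add atoms: none
Why: Luche 1,2-reduction: hydride attacks the cyclopentenone carbonyl from the face opposite the axial angular methyl and gives the 2β-allylic alcohol.

**Step 9**
Reactants: 10 (2S,7S,7aS)-7-bromo-7a-methyl-2,4,5,6,7,7a-hexahydro-1H-inden-2-ol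
Product: 11 tert-butyl{[(2S,7S,7aS)-7-bromo-7a-methyl-2,4,5,6,7,7a-hexahydro-1H-inden-2-yl]oxy}dimethylsilane
Conditions: TBSCl, imidazole, DMF, rt
Reagents that add atoms: tert-butyldimethylsilyl chloride, CC(C)(C)[Si](C)(C)Cl
Why: Silylation gives a bulky β-silyloxy group that survives the following oxidations and organometallic steps and later steers the cuprate to the α face.

**Step 10**
Reactants: 11 tert-butyl{[(2S,7S,7aS)-7-bromo-7a-methyl-2,4,5,6,7,7a-hexahydro-1H-inden-2-yl]oxy}dimethylsilane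
Product: 13 7β-bromo-2β-[(tert-butyldimethylsilyl)oxy]-7a-methyl-1,2,5,6,7,7a-hexahydro-4H-inden-4-one, via C4 allylic alcohols 12 (not isolated)
Conditions: SeO2 (0.5 equiv), t-BuOOH, CH2Cl2, rt; then Dess–Martin periodinane, NaHCO3, CH2Cl2, rt
Reagents that add atoms: selenium dioxide, O=[Se]=O; tert-butyl hydroperoxide, CC(C)(C)OO (source of the new oxygen)
Why: Riley allylic oxidation (ene reaction then [2,3]-sigmatropic shift) hydroxylates the only CH2 next to the more substituted alkene carbon, and Dess–Martin oxidation of the crude carbinols erases that stereocentre to give the enone.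

**Step 11**
Reactants: 13 7β-bromo-2β-[(tert-butyldimethylsilyl)oxy]-7a-methyl-1,2,5,6,7,7a-hexahydro-4H-inden-4-one
Product: 14 7β-bromo-2β-[(tert-butyldimethylsilyl)oxy]-3α-ethenyl-7a-methyl-3aα-H-octahydro-4H-inden-4-one (trans-fused)
Conditions: CH2=CHMgBr (4 equiv), CuBr·SMe2 (2 equiv), THF, −78 → −40 °C; then NH4Cl (aq), −78 °C
Reagents that add atoms: vinylmagnesium bromide, C=C[Mg]Br
Why: Cuprate 1,4-addition delivers the vinyl group to C3 anti to the adjacent 2β-silyloxy group and the angular methyl (3α), and axial protonation of the cold enolate on the face opposite the axial methyl gives the trans ring fusion (3aα-H).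

**Step 12**
Reactants: 14 7β-bromo-2β-[(tert-butyldimethylsilyl)oxy]-3α-ethenyl-7a-methyl-3aα-H-octahydro-4H-inden-4-one
Product: 15 7β-bromo-2β-[(tert-butyldimethylsilyl)oxy]-3α-ethenyl-4α,7a-dimethyl-3aα-H-octahydro-1H-inden-4β-ol
Conditions: MeLi, CeCl3, THF, −78 °C
Reagents that add atoms: methyllithium, [Li]C
Why: Organocerium 1,2-addition: the weakly basic methyl nucleophile attacks the ketone equatorially, away from the syn-axial angular methyl, setting 4α-CH3/4β-OH without epimerising C3a.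

**Step 13**
Reactants: 15 7β-bromo-2β-[(tert-butyldimethylsilyl)oxy]-3α-ethenyl-4α,7a-dimethyl-3aα-H-octahydro-1H-inden-4β-ol
Product: 16 7β-bromo-2β-[(tert-butyldimethylsilyl)oxy]-4β-hydroxy-4α,7a-dimethyl-3aα-H-octahydro-1H-indene-3α-carbaldehyde
Conditions: OsO4 (2 mol%), NaIO4, 2,6-lutidine, 1,4-dioxane/H2O (3:1), rt
Reagents that add atoms: OsO4, O=[Os](=O)(=O)=O; NaIO4, [Na+].[O-]I(=O)(=O)=O (source of the aldehyde oxygen)
Why: Lemieux–Johnson oxidation (catalytic dihydroxylation with in situ periodate cleavage) cuts the only alkene to the aldehyde, whose 3α configuration (trans to both neighbours) is also the thermodynamic one.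

**Step 14**
Reactants: 17 pent-4-ynoic acid
Product: 18 4-iodopent-4-enoic acid
Conditions: NaI, Me3SiCl, H2O, MeCN, rt
Reagents that add atoms: sodium iodide, [Na+].[I-]
Why: Markovnikov hydroiodination of the terminal alkyne by HI generated in the flask gives the 2-iodoalkene.

**Step 15**
Reactants: 18 4-iodopent-4-enoic acid
Product: 19 tert-butyl 4-iodopent-4-enoate
Conditions: Cl3CC(=NH)Ot-Bu, BF3·OEt2 (cat.), CH2Cl2/cyclohexane, rt
Reagents that add atoms: tert-butyl 2,2,2-trichloroacetimidate, CC(C)(C)OC(=N)C(Cl)(Cl)Cl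
Why: Acid-catalysed imidate alkylation esterifies the acid without touching the vinyl iodide, and the tert-butyl ester cannot lactonise onto the later carbinol.

**Step 16**
Reactants: 16 7β-bromo-2β-[(tert-butyldimethylsilyl)oxy]-4β-hydroxy-4α,7a-dimethyl-3aα-H-octahydro-1H-indene-3α-carbaldehyde; 19 tert-butyl 4-iodopent-4-enoate
Product: 20 tert-butyl 5-hydroxy-4-methylidene-5-Ind-pentanoate (Ind = 7β-bromo-2β-[(tert-butyldimethylsilyl)oxy]-4β-hydroxy-4α,7a-dimethyl-3aα-H-octahydro-1H-inden-3α-yl; both C5 epimers)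
Conditions: CrCl2 (4 equiv), NiCl2 (2 mol%), DMF, rt
Reagents that add atoms: none
Why: Nozaki–Hiyama–Kishi coupling: the alkenylchromium species made in situ adds only to the aldehyde and tolerates the ester, the alkyl bromide and the free tertiary alcohol; the new carbinol centre forms as a mixture that converges in step 18.

**Step 17**
Reactants: 20 tert-butyl 5-hydroxy-4-methylidene-5-Ind-pentanoate
Product: 21 tert-butyl 4-methylidene-5-(2-methylpropanoyloxy)-5-Ind-pentanoate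
Conditions: (i-PrCO)2O, Et3N, 4-(dimethylamino)pyridine (cat.), CH2Cl2, rt
Reagents that add atoms: 2-methylpropanoic anhydride, CC(C)C(=O)OC(=O)C(C)C
Why: Nucleophile-catalysed acylation esterifies the secondary allylic alcohol, while the tertiary alcohol is too hindered to react.

**Step 18**
Reactants: 21 tert-butyl 4-methylidene-5-(2-methylpropanoyloxy)-5-Ind-pentanoate
Product: 24 (4E)-7-tert-butoxy-2,2-dimethyl-7-oxo-4-(Ind-methylidene)heptanoic acid, via bis-silyl ketene acetal 22 (not isolated), via trimethylsilyl ester 23 (not isolated)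
Conditions: LiN(i-Pr)2 (3.5 equiv), Me3SiCl, THF, −78 → 60 °C; then 1 M HCl, rt
Reagents that add atoms: chlorotrimethylsilane, C[Si](C)(C)Cl (silicon kept only in 22 and 23)
Why: Ireland–Claisen rearrangement: the [3,3]-shift through a chair transition state with the bulky hydrindanyl group pseudo-equatorial gives the (E)-trisubstituted alkene from either carbinol epimer and forges the quaternary CMe2 carbon, while the spectator tert-butyl ketene acetal reverts to the ester on acidic work-up.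

**Step 19**
Reactants: 24 (4E)-7-tert-butoxy-2,2-dimethyl-7-oxo-4-(Ind-methylidene)heptanoic acid
Product: 25 7-tert-butyl 1-methyl (4E)-2,2-dimethyl-4-(Ind-methylidene)heptanedioate
Conditions: Me3SiCHN2, MeOH/toluene, 0 °C
Reagents that add atoms: (trimethylsilyl)diazomethane, C[Si](C)(C)C=[N+]=[N-]
Why: O-Methylation of the carboxylic acid by the diazoalkane (protonation then SN2) gives the methyl ester under neutral conditions.

**Step 20**
Reactants: 25 7-tert-butyl 1-methyl (4E)-2,2-dimethyl-4-(Ind-methylidene)heptanedioate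
Product: 26 tert-butyl (5E)-3,3-dimethyl-2-oxo-5-(Ind-methylidene)cyclohexane-1-carboxylate
Conditions: KOt-Bu (3 equiv), THF, 0 °C → rt; then NH4Cl (aq)
Reagents that add atoms: none
Why: Dieckmann condensation: only the tert-butyl ester can enolise and its enolate closes the six-membered ring A on the methyl ester, the stable β-keto ester enolate driving the equilibrium.

**Step 21**
Reactants: 26 tert-butyl (5E)-3,3-dimethyl-2-oxo-5-(Ind-methylidene)cyclohexane-1-carboxylate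
Product: 28 (4E)-2,2-dimethyl-4-(Ind-methylidene)cyclohexan-1-one, via β-keto acid 27 (not isolated)
Conditions: 1,4-dioxane/H2O (10:1), 140 °C, sealed tube
Reagents that add atoms: none
Why: Thermal dealkoxycarbonylation: the tert-butyl β-keto ester loses isobutene and the β-keto acid decarboxylates under neutral conditions that spare the alkyl bromide, the silyl ether and the alkene geometry.

**Step 22**
Reactants: 28 (4E)-2,2-dimethyl-4-(Ind-methylidene)cyclohexan-1-one
Product: 29 (4E)-4-[(7β-bromo-2β,4β-dihydroxy-4α,7a-dimethyl-3aα-H-octahydro-1H-inden-3α-yl)methylidene]-2,2-dimethylcyclohexan-1-one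
Conditions: HF·pyridine, THF, 0 °C → rt
Reagents that add atoms: none
Why: Fluoride-mediated desilylation frees the 2β-alcohol.

**Step 23**
Reactants: 29 (4E)-4-[(7β-bromo-2β,4β-dihydroxy-4α,7a-dimethyl-3aα-H-octahydro-1H-inden-3α-yl)methylidene]-2,2-dimethylcyclohexan-1-one
Product: 30 7β-bromo-3α-[(E)-(3,3-dimethyl-4-oxocyclohexylidene)methyl]-4β-hydroxy-4α,7a-dimethyl-3aα-H-octahydro-1H-inden-2α-yl 4-nitrobenzoate
Conditions: 4-O2NC6H4CO2H, PPh3, DIAD, toluene, 0 °C → rt
Reagents that add atoms: 4-nitrobenzoic acid, OC(=O)c1ccc(cc1)[N+](=O)[O-]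
Why: Mitsunobu reaction: SN2 displacement of the activated 2β-oxyphosphonium group by 4-nitrobenzoate inverts C2 to the 2α configuration of the target, and the tertiary alcohol cannot react.

**Step 24**
Reactants: 30 7β-bromo-3α-[(E)-(3,3-dimethyl-4-oxocyclohexylidene)methyl]-4β-hydroxy-4α,7a-dimethyl-3aα-H-octahydro-1H-inden-2α-yl 4-nitrobenzoate
Product: 31 7β-bromo-4β-hydroxy-3α-{(E)-[(4R)-4-hydroxy-3,3-dimethylcyclohexylidene]methyl}-4α,7a-dimethyl-3aα-H-octahydro-1H-inden-2α-yl 4-nitrobenzoate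
Conditions: (S)-1-methyl-3,3-diphenyltetrahydro-1H,3H-pyrrolo[1,2-c][1,3,2]oxazaborole (0.5 equiv), catecholborane, toluene, −78 °C
Reagents that add atoms: none
Why: Corey–Bakshi–Shibata reduction: the oxazaborolidine distinguishes the quaternary CMe2 flank (large) from the CH2 flank (small) and delivers hydride to give the (R)-carbinol under catalyst control, the remote hydrindane centres having no influence.

**Step 25**
Reactants: 31 7β-bromo-4β-hydroxy-3α-{(E)-[(4R)-4-hydroxy-3,3-dimethylcyclohexylidene]methyl}-4α,7a-dimethyl-3aα-H-octahydro-1H-inden-2α-yl 4-nitrobenzoate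
Product: 32 7β-bromo-3α-{(E)-[(4S)-4-bromo-3,3-dimethylcyclohexylidene]methyl}-4β-hydroxy-4α,7a-dimethyl-3aα-H-octahydro-1H-inden-2α-yl 4-nitrobenzoate
Conditions: PPh3, CBr4, toluene, 0 → 60 °C
Reagents that add atoms: tetrabromomethane, BrC(Br)(Br)Br
Why: Appel reaction with SN2 inversion turns the (R)-carbinol into the (S)-bromide of ring A, while the hindered tertiary alcohol and the ester stay untouched.

**Step 26**
Reactants: 32 7β-bromo-3α-{(E)-[(4S)-4-bromo-3,3-dimethylcyclohexylidene]methyl}-4β-hydroxy-4α,7a-dimethyl-3aα-H-octahydro-1H-inden-2α-yl 4-nitrobenzoate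
Product: 33 target
Conditions: K2CO3, MeOH, rt
Reagents that add atoms: none
Why: Base-catalysed transesterification (methanolysis) removes the 4-nitrobenzoate and releases the target without disturbing the two secondary bromides.

**Compound list**
1 | 2-methylcyclohexane-1,3-dione | CC1C(=O)CCCC1=O | starting material
2 | 3-bromoprop-1-yne (propargyl bromide) | C#CCBr | starting material
3 | 2-methyl-2-(prop-2-yn-1-yl)cyclohexane-1,3-dione | CC1(CC#C)C(=O)CCCC1=O | intermediate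
4 | (2R,3R)-3-hydroxy-2-methyl-2-(prop-2-yn-1-yl)cyclohexan-1-one | C#CC[C@]1(C)[C@H](O)CCCC1=O | intermediate
5 | (2R,3R)-3-[(tert-butyldimethylsilyl)oxy]-2-methyl-2-(prop-2-yn-1-yl)cyclohexan-1-one | C#CC[C@]1(C)[C@H](O[Si](C)(C)C(C)(C)C)CCCC1=O | intermediate
6 | (2R,3R)-3-[(tert-butyldimethylsilyl)oxy]-2-methyl-2-(2-oxopropyl)cyclohexan-1-one | CC(=O)C[C@]1(C)[C@H](O[Si](C)(C)C(C)(C)C)CCCC1=O | intermediate
7 | (7R,7aS)-7-[(tert-butyldimethylsilyl)oxy]-7a-methyl-1,4,5,6,7,7a-hexahydro-2H-inden-2-one (7α-OTBS) | O=C1C[C@]2(C)[C@H](O[Si](C)(C)C(C)(C)C)CCCC2=C1 | intermediate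
8 | (7R,7aS)-7-hydroxy-7a-methyl-1,4,5,6,7,7a-hexahydro-2H-inden-2-one (7α-OH) | O=C1C[C@]2(C)[C@H](O)CCCC2=C1 | intermediate
9 | (7S,7aS)-7-bromo-7a-methyl-1,4,5,6,7,7a-hexahydro-2H-inden-2-one (7β-Br) | O=C1C[C@]2(C)[C@@H](Br)CCCC2=C1 | intermediate
10 | (2S,7S,7aS)-7-bromo-7a-methyl-2,4,5,6,7,7a-hexahydro-1H-inden-2-ol (2β-OH) | O[C@H]1C[C@]2(C)[C@@H](Br)CCCC2=C1 | intermediate
11 | tert-butyl{[(2S,7S,7aS)-7-bromo-7a-methyl-2,4,5,6,7,7a-hexahydro-1H-inden-2-yl]oxy}dimethylsilane | CC(C)(C)[Si](C)(C)O[C@H]1C[C@]2(C)[C@@H](Br)CCCC2=C1 | intermediate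
12 | 7β-bromo-2β-[(tert-butyldimethylsilyl)oxy]-7a-methyl-2,4,5,6,7,7a-hexahydro-1H-inden-4-ol (both C4 epimers) | CC(C)(C)[Si](C)(C)O[C@H]1C[C@]2(C)[C@@H](Br)CCC(O)C2=C1 | intermediate
13 | 7β-bromo-2β-[(tert-butyldimethylsilyl)oxy]-7a-methyl-1,2,5,6,7,7a-hexahydro-4H-inden-4-one | CC(C)(C)[Si](C)(C)O[C@H]1C[C@]2(C)[C@@H](Br)CCC(=O)C2=C1 | intermediate
14 | 7β-bromo-2β-[(tert-butyldimethylsilyl)oxy]-3α-ethenyl-7a-methyl-3aα-H-octahydro-4H-inden-4-one (trans-fused) | C=C[C@@H]1[C@@H](O[Si](C)(C)C(C)(C)C)C[C@]2(C)[C@@H](Br)CCC(=O)[C@@H]12 | intermediate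
15 | 7β-bromo-2β-[(tert-butyldimethylsilyl)oxy]-3α-ethenyl-4α,7a-dimethyl-3aα-H-octahydro-1H-inden-4β-ol | C=C[C@@H]1[C@@H](O[Si](C)(C)C(C)(C)C)C[C@]2(C)[C@@H](Br)CC[C@@](C)(O)[C@@H]12 | intermediate
16 | 7β-bromo-2β-[(tert-butyldimethylsilyl)oxy]-4β-hydroxy-4α,7a-dimethyl-3aα-H-octahydro-1H-indene-3α-carbaldehyde | O=C[C@@H]1[C@@H](O[Si](C)(C)C(C)(C)C)C[C@]2(C)[C@@H](Br)CC[C@@](C)(O)[C@@H]12 | intermediate
17 | pent-4-ynoic acid | C#CCCC(=O)O | starting material
18 | 4-iodopent-4-enoic acid | C=C(I)CCC(=O)O | intermediate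
19 | tert-butyl 4-iodopent-4-enoate | C=C(I)CCC(=O)OC(C)(C)C | intermediate
20 | tert-butyl 5-hydroxy-4-methylidene-5-Ind-pentanoate (Ind = 7β-bromo-2β-[(tert-butyldimethylsilyl)oxy]-4β-hydroxy-4α,7a-dimethyl-3aα-H-octahydro-1H-inden-3α-yl; both C5 epimers) | C=C(CCC(=O)OC(C)(C)C)C(O)[C@@H]1[C@@H](O[Si](C)(C)C(C)(C)C)C[C@]2(C)[C@@H](Br)CC[C@@](C)(O)[C@@H]12 | intermediate
21 | tert-butyl 4-methylidene-5-(2-methylpropanoyloxy)-5-Ind-pentanoate (Ind as in 20) | C=C(CCC(=O)OC(C)(C)C)C(OC(=O)C(C)C)[C@@H]1[C@@H](O[Si](C)(C)C(C)(C)C)C[C@]2(C)[C@@H](Br)CC[C@@](C)(O)[C@@H]12 | intermediate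
22 | bis(trimethylsilyl ketene acetal) of 21 (isobutyrate and tert-butyl ester both as O-silyl ketene acetals) | C=C(CC=C(O[Si](C)(C)C)OC(C)(C)C)C(OC(O[Si](C)(C)C)=C(C)C)[C@@H]1[C@@H](O[Si](C)(C)C(C)(C)C)C[C@]2(C)[C@@H](Br)CC[C@@](C)(O)[C@@H]12 | intermediate
23 | trimethylsilyl (4E)-7-tert-butoxy-2,2-dimethyl-4-(Ind-methylidene)-7-(trimethylsilyloxy)hept-6-enoate | C[Si](C)(C)OC(=O)C(C)(C)C/C(=C/[C@@H]1[C@@H](O[Si](C)(C)C(C)(C)C)C[C@]2(C)[C@@H](Br)CC[C@@](C)(O)[C@@H]12)CC=C(O[Si](C)(C)C)OC(C)(C)C | intermediate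
24 | (4E)-7-tert-butoxy-2,2-dimethyl-7-oxo-4-(Ind-methylidene)heptanoic acid | OC(=O)C(C)(C)C/C(=C/[C@@H]1[C@@H](O[Si](C)(C)C(C)(C)C)C[C@]2(C)[C@@H](Br)CC[C@@](C)(O)[C@@H]12)CCC(=O)OC(C)(C)C | intermediate
25 | 7-tert-butyl 1-methyl (4E)-2,2-dimethyl-4-(Ind-methylidene)heptanedioate | COC(=O)C(C)(C)C/C(=C/[C@@H]1[C@@H](O[Si](C)(C)C(C)(C)C)C[C@]2(C)[C@@H](Br)CC[C@@](C)(O)[C@@H]12)CCC(=O)OC(C)(C)C | intermediate
26 | tert-butyl (5E)-3,3-dimethyl-2-oxo-5-(Ind-methylidene)cyclohexane-1-carboxylate (C1 epimers) | CC1(C)C/C(=C/[C@@H]2[C@@H](O[Si](C)(C)C(C)(C)C)C[C@]3(C)[C@@H](Br)CC[C@@](C)(O)[C@@H]23)CC(C(=O)OC(C)(C)C)C1=O | intermediate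
27 | (5E)-3,3-dimethyl-2-oxo-5-(Ind-methylidene)cyclohexane-1-carboxylic acid | CC1(C)C/C(=C/[C@@H]2[C@@H](O[Si](C)(C)C(C)(C)C)C[C@]3(C)[C@@H](Br)CC[C@@](C)(O)[C@@H]23)CC(C(=O)O)C1=O | intermediate
28 | (4E)-2,2-dimethyl-4-(Ind-methylidene)cyclohexan-1-one | CC1(C)C/C(=C/[C@@H]2[C@@H](O[Si](C)(C)C(C)(C)C)C[C@]3(C)[C@@H](Br)CC[C@@](C)(O)[C@@H]23)CCC1=O | intermediate
29 | (4E)-4-[(7β-bromo-2β,4β-dihydroxy-4α,7a-dimethyl-3aα-H-octahydro-1H-inden-3α-yl)methylidene]-2,2-dimethylcyclohexan-1-one | CC1(C)C/C(=C/[C@@H]2[C@@H](O)C[C@]3(C)[C@@H](Br)CC[C@@](C)(O)[C@@H]23)CCC1=O | intermediate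
30 | 7β-bromo-3α-[(E)-(3,3-dimethyl-4-oxocyclohexylidene)methyl]-4β-hydroxy-4α,7a-dimethyl-3aα-H-octahydro-1H-inden-2α-yl 4-nitrobenzoate | CC1(C)C/C(=C/[C@@H]2[C@H](OC(=O)c4ccc(cc4)[N+](=O)[O-])C[C@]3(C)[C@@H](Br)CC[C@@](C)(O)[C@@H]23)CCC1=O | intermediate
31 | 7β-bromo-4β-hydroxy-3α-{(E)-[(4R)-4-hydroxy-3,3-dimethylcyclohexylidene]methyl}-4α,7a-dimethyl-3aα-H-octahydro-1H-inden-2α-yl 4-nitrobenzoate | CC1(C)C/C(=C/[C@@H]2[C@H](OC(=O)c4ccc(cc4)[N+](=O)[O-])C[C@]3(C)[C@@H](Br)CC[C@@](C)(O)[C@@H]23)CC[C@H]1O | intermediate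
32 | 7β-bromo-3α-{(E)-[(4S)-4-bromo-3,3-dimethylcyclohexylidene]methyl}-4β-hydroxy-4α,7a-dimethyl-3aα-H-octahydro-1H-inden-2α-yl 4-nitrobenzoate | CC1(C)C/C(=C/[C@@H]2[C@H](OC(=O)c4ccc(cc4)[N+](=O)[O-])C[C@]3(C)[C@@H](Br)CC[C@@](C)(O)[C@@H]23)CC[C@@H]1Br | intermediate
33 | 7β-bromo-3α-{(E)-[(4S)-4-bromo-3,3-dimethylcyclohexylidene]methyl}-4α,7a-dimethyl-3aα-H-octahydro-1H-indene-2α,4β-diol | CC1(C)C/C(=C/[C@@H]2[C@H](O)C[C@]3(C)[C@@H](Br)CC[C@@](C)(O)[C@@H]23)CC[C@@H]1Br | target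

**Totals**
Total step count: 26. Longest linear sequence: 24 steps (steps 1–13 and 16–26, from 2-methylcyclohexane-1,3-dione); the iodide branch is steps 14–15.

**Three steps most likely to fail, with fallbacks**

Step 7 (Appel inversion at the neopentyl C7 carbinol): SN2 next to the quaternary C7a is slow, and E2 to the 6,7-alkene competes on heating. The fallback sets out from 8. Tf2O and pyridine in CH2Cl2 at −40 °C give (7R,7aS)-7a-methyl-2-oxo-2,4,5,6,7,7a-hexahydro-1H-inden-7-yl trifluoromethanesulfonate F1. This is isolated cold and displaced in a separate SN2 step by Bu4NBr in toluene at 0 °C → rt. The far better leaving group lets the inversion run below the temperature at which elimination takes over. The fallback comes back to the route at 9.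

Step 10 (Riley oxidation): yield and regiochemistry with SeO2 can be poor on this allylic silyl ether. The fallback sets out from 9 and uses the vinylogous enol ether logic known from steroid 3,5-dienol ethers.
- TBSOTf and Et3N (CH2Cl2, 0 °C) give the extended silyl dienol ether {[(7S,7aS)-7-bromo-7a-methyl-5,6,7,7a-tetrahydro-1H-inden-2-yl]oxy}(tert-butyl)dimethylsilane F2.
- mCPBA (NaHCO3, CH2Cl2, 0 °C) attacks the γ-terminus and gives 7β-bromo-4-hydroxy-7a-methyl-1,4,5,6,7,7a-hexahydro-2H-inden-2-one F3.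
- Ac2O/pyridine gives 7β-bromo-7a-methyl-2-oxo-2,4,5,6,7,7a-hexahydro-1H-inden-4-yl acetate F4.
- Luche reduction (NaBH4, CeCl3·7H2O, MeOH, −78 °C) gives 7β-bromo-2β-hydroxy-7a-methyl-2,4,5,6,7,7a-hexahydro-1H-inden-4-yl acetate F5.
- TBSCl/imidazole gives 7β-bromo-2β-[(tert-butyldimethylsilyl)oxy]-7a-methyl-2,4,5,6,7,7a-hexahydro-1H-inden-4-yl acetate F6.
- K2CO3 in MeOH at 0 °C removes the acetate and the fallback comes back to the route at 12, which is oxidised to 13 with Dess–Martin periodinane as in the second stage of step 10.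

Step 18 (Ireland–Claisen rearrangement): three acidic sites must be deprotonated and a hindered tetrasubstituted ketene acetal must rearrange on a crowded substrate. The fallback sets out from 16 and builds the same (E)-alkene by olefination instead of a sigmatropic shift.
- 5-tert-Butyl 1-ethyl 2-(diethoxyphosphoryl)pentanedioate F7 is made from triethyl phosphonoacetate and tert-butyl acrylate (NaOEt cat.).
- F7 is deprotonated with NaH (THF, 0 °C) and condensed with 16 in a Horner–Wadsworth–Emmons reaction to give 5-tert-butyl 1-ethyl (2E)-2-(Ind-methylidene)pentanedioate F8.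
- i-Bu2AlH (CH2Cl2, −78 °C) reduces only the conjugated ethyl ester to tert-butyl (4E)-4-(hydroxymethyl)-5-Ind-pent-4-enoate F9.
- CBr4/PPh3 (CH2Cl2, 0 °C) gives tert-butyl (4E)-4-(bromomethyl)-5-Ind-pent-4-enoate F10.
- Alkylation of the lithium enolate of methyl 2-methylpropanoate (LiN(i-Pr)2, THF, −78 °C) with F10 forms the quaternary carbon, and the fallback comes back to the route at 25.

**Further compounds**
F1 | step 7 | (7R,7aS)-7a-methyl-2-oxo-2,4,5,6,7,7a-hexahydro-1H-inden-7-yl trifluoromethanesulfonate | O=C1C[C@]2(C)[C@H](OS(=O)(=O)C(F)(F)F)CCCC2=C1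
F2 | step 10 | {[(7S,7aS)-7-bromo-7a-methyl-5,6,7,7a-tetrahydro-1H-inden-2-yl]oxy}(tert-butyl)dimethylsilane | CC(C)(C)[Si](C)(C)OC1=CC2=CCC[C@H](Br)[C@@]2(C)C1
F3 | step 10 | 7β-bromo-4-hydroxy-7a-methyl-1,4,5,6,7,7a-hexahydro-2H-inden-2-one (C4 epimers) | O=C1C[C@]2(C)[C@@H](Br)CCC(O)C2=C1
F4 | step 10 | 7β-bromo-7a-methyl-2-oxo-2,4,5,6,7,7a-hexahydro-1H-inden-4-yl acetate | O=C1C[C@]2(C)[C@@H](Br)CCC(OC(C)=O)C2=C1
F5 | step 10 | 7β-bromo-2β-hydroxy-7a-methyl-2,4,5,6,7,7a-hexahydro-1H-inden-4-yl acetate | O[C@H]1C[C@]2(C)[C@@H](Br)CCC(OC(C)=O)C2=C1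
F6 | step 10 | 7β-bromo-2β-[(tert-butyldimethylsilyl)oxy]-7a-methyl-2,4,5,6,7,7a-hexahydro-1H-inden-4-yl acetate | CC(C)(C)[Si](C)(C)O[C@H]1C[C@]2(C)[C@@H](Br)CCC(OC(C)=O)C2=C1
F7 | step 18 | 5-tert-butyl 1-ethyl 2-(diethoxyphosphoryl)pentanedioate | CCOC(=O)C(CCC(=O)OC(C)(C)C)P(=O)(OCC)OCC
F8 | step 18 | 5-tert-butyl 1-ethyl (2E)-2-(Ind-methylidene)pentanedioate | CCOC(=O)/C(=C/[C@@H]1[C@@H](O[Si](C)(C)C(C)(C)C)C[C@]2(C)[C@@H](Br)CC[C@@](C)(O)[C@@H]12)CCC(=O)OC(C)(C)C
F9 | step 18 | tert-butyl (4E)-4-(hydroxymethyl)-5-Ind-pent-4-enoate | OC/C(=C/[C@@H]1[C@@H](O[Si](C)(C)C(C)(C)C)C[C@]2(C)[C@@H](Br)CC[C@@](C)(O)[C@@H]12)CCC(=O)OC(C)(C)C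
F10 | step 18 | tert-butyl (4E)-4-(bromomethyl)-5-Ind-pent-4-enoate | BrC/C(=C/[C@@H]1[C@@H](O[Si](C)(C)C(C)(C)C)C[C@]2(C)[C@@H](Br)CC[C@@](C)(O)[C@@H]12)CCC(=O)OC(C)(C)C
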